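The hour is the unit to hold on to: the rate constants below are per hour and the stays are in hours, so each product of the two is a pure number.

    substrate ⇌ intermediate A (K1 = 2.20, k1 = 0.0425 /h)
    substrate → side product (k2 = 0.0404 /h)
    substrate → intermediate B (k3 = 0.0329 /h)
    intermediate A → target (k4 = 0.0254 /h)
    intermediate B → target (k5 = 0.0788 /h)
    target ⇌ isomer of the product (K6 = 0.476, k6 = 0.00657 /h)

| setting | theta | beta | gamma | eta |
|---|---|---|---|---|
| substrate | 2.6 M | 2.6 M | 2.6 M | 2.6 M |
| remark | a single well-mixed tank run continuously and read at steady state, 12 h in it on average | plug flow through a tube for 12 h, no back-mixing | a closed flask charged with all of it at once and left for 12 h | a single well-mixed tank run continuously and read at steady state, 36.0 h in it on average |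
| time |  | 12 h | 12 h |  |

- the set-up with the highest share of target in all that became target or side product or isomer of the product, at the outlet or at the end ("none" if the first two lie within 2 percentage points) (theta / beta / gamma / eta / none)
- share of target in all that became target or side product or isomer of the product, at the outlet or at the end, theta
- share of target in all that became target or side product or isomer of the product, at the outlet or at the end, beta
- share of target in all that became target or side product or isomer of the product, at the outlet or at the end, gamma
- share of target in all that became target or side product or isomer of the product, at the outlet or at the end, eta

- the stated concentrations are those of everything mixed, before any reaction; amounts are the same in each set-up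
- run time (beta): 12 h

**What does a steady well-mixed tank do to an intermediate with a first-order exit?** It gives it two drains. The reaction removes k·c(intermediate B), and the outflow removes c(intermediate B) divided by the mean stay. The ratio of the two drains is the rate constant times the mean stay. In the eta tank, for intermediate B, that ratio is 2.84. I call it the stay number, the Damköhler number of that step: what has passed through the step, per unit still standing at the outlet.

**Where is the zero of this scale?** At a stay number of one, where the split is even: as much has reacted on as flows out unreacted. Of what enters intermediate B, the passed fraction is the stay number over one plus the stay number.

**And these two tanks?** The theta tank has 0.946, just under even, so 48.6% passes. The eta tank has a larger number, so 73.9% passes. For the step from intermediate A to target, the numbers are 0.305 and 0.914, both below even, and the way back to substrate is a further drain on intermediate A.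

**But a longer stay makes more side product too. Where is the gain?** Side product forms in one step and pays no such toll, whereas target through intermediate B pays it. Per unit of side product, this route delivers 0.396 in the theta tank and 0.602 in the eta tank, whatever the level of substrate in the tank.

**Your verdict?** I put eta above theta. The tube and the flask give every parcel the same 12 h under first-order steps, so they should tie. I do not reckon tube against tank.

The forecast names eta, with 35.3% for theta, 32.4% for beta, 32.4% for gamma and 42.5% for eta, on the ground that “the longer time lets far more material through the intermediates to target”.

The simulation gives 35.3%, 32.4%, 32.4% and 42.5% in the same order, with eta highest, as forecast. In the eta tank, 6.48% of the charge stands as intermediate B at the outlet, so the stay number says 18.4% of the charge has left it for target. The entry to that route, the passing of substrate into intermediate B, may be called the main reason for the share of target in the gamma flask: with it struck out, the gamma share falls from 32.4% to 13.0%. In the theta tank, 14.4% of the charge stands as intermediate A, and its stay number of 0.305 gives 4.39% of the charge passed to target.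

The constants used here stand for no real mixture.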